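## Retrosynthetic overview

1. Diene: a C=C disconnection takes aldehyde 1 back from diene 2 (Wittig methylenation).
2. Dienophile: a Knoevenagel disconnection of the exocyclic CH2 gives curcumin 3 plus formaldehyde; the 1,1-diacylethylene 4 is made in the flask.
3. Key disconnection: the C1–C2 and C5–C6 bonds of the cyclohexene, an "ortho"-selective [4+2] of 4 with 2 under a chiral Brønsted acid. The O-closed dihydropyran 5 is a detour that feeds the same product, target 6.
4. Ring order: there is one carbocycle; it is formed last, in the step that also sets the only stereocentre (C2, R).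

Assumption: the target stereocentre (ring carbon bearing the 3,4-dimethoxyphenyl group) is (R) by CIP analysis of the given SMILES; the sense of induction of the new step cannot be predicted, so it is to be established on a first analytical run (chiral HPLC, then X-ray/ECD).

Catalyst A: 3,3′-bis(2,4,6-triisopropylphenyl)-1,1′-binaphthyl-2,2′-diyl N-triflylphosphoramide, a chiral Brønsted acid.

## Route

Step 1
Reactants: 1 (E)-3-(3,4-dimethoxyphenyl)prop-2-enal (3,4-dimethoxycinnamaldehyde)
Product: 2 (E)-1-(3,4-dimethoxyphenyl)buta-1,3-diene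
Conditions: Ph3PCH3Br (1.3 equiv), KOtBu (1.25 equiv), THF, 0 °C → rt; isolate cold and use fresh
Reagents that add atoms: methyltriphenylphosphonium bromide, C[P+](c1ccccc1)(c1ccccc1)c1ccccc1.[Br-]
Why: Wittig olefination with the non-stabilised ylide Ph3P=CH2 adds 1,2 to the enal, leaves the existing (E)-alkene untouched and creates no stereocentre.

Step 2
Reactants: 3 curcumin (1.0 equiv); 2 (E)-1-(3,4-dimethoxyphenyl)buta-1,3-diene (2.0 equiv)
Product: 6 (2E,2′E)-1,1′-[(2R)-2-(3,4-dimethoxyphenyl)cyclohex-3-ene-1,1-diyl]bis[3-(4-hydroxy-3-methoxyphenyl)prop-2-en-1-one], via 4-methylenecurcumin 4 (not isolated), via O-closed dihydropyran isomer 5 (not isolated)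
Conditions: (CH2O)n (1.2 equiv), catalyst A (5 mol %, the enantiomer that furnishes (2R)-6), 5 Å MS, CHCl3, 0 °C; then Et3N quench at 0 °C
Reagents that add atoms: paraformaldehyde (reacts as formaldehyde), C=O
Why: Proposed new method: a chiral N-triflylphosphoramide is asked to run an asymmetric three-component Knoevenagel/[4+2] on a free 1,3-diketone — the acid condenses the curcumin enol with formaldehyde to the doubly activated dienophile 4 and then protonates one of its carbonyl groups; the unsubstituted terminus of diene 2 attacks the exocyclic CH2 ("ortho" regiochemistry) and the aryl-bearing terminus closes onto the α-carbon next to the catalyst-bound carbonyl, so the 3,3′-aryl walls of the chiral counter-anion decide which enantiotopic face of that terminus bonds and set C2 as (R); O-closure of the same aryl-allyl cation/enol pair gives 5, which re-ionises under the acid and is funnelled into the irreversibly C–C-closed 6, so periselectivity is not product-determining, and the β-aryl enone arms of curcumin are far poorer dienophiles than the 1,1-diacylethylene; closest known reaction types are the chiral N-triflylphosphoramide-catalysed Diels–Alder reaction of vinyl ketones with dienes and the achiral domino Knoevenagel/(hetero-)Diels–Alder reaction of 1,3-dicarbonyls with formaldehyde.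

## Compound list

1 | (E)-3-(3,4-dimethoxyphenyl)prop-2-enal (3,4-dimethoxycinnamaldehyde) | COc1ccc(/C=C/C=O)cc1OC | starting material
2 | (E)-1-(3,4-dimethoxyphenyl)buta-1,3-diene | COc1ccc(/C=C/C=C)cc1OC | intermediate
3 | curcumin, (1E,6E)-1,7-bis(4-hydroxy-3-methoxyphenyl)hepta-1,6-diene-3,5-dione (drawn as the diketone; mainly enol) | COc1cc(/C=C/C(=O)CC(=O)/C=C/c2ccc(O)c(OC)c2)ccc1O | starting material
4 | 4-methylenecurcumin, (1E,6E)-1,7-bis(4-hydroxy-3-methoxyphenyl)-4-methylidenehepta-1,6-diene-3,5-dione | COc1cc(/C=C/C(=O)C(=C)C(=O)/C=C/c2ccc(O)c(OC)c2)ccc1O | intermediate (not isolated)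
5 | (2E)-1-{2-[(E)-2-(3,4-dimethoxyphenyl)ethenyl]-6-[(E)-2-(4-hydroxy-3-methoxyphenyl)ethenyl]-3,4-dihydro-2H-pyran-5-yl}-3-(4-hydroxy-3-methoxyphenyl)prop-2-en-1-one (C2 configuration undefined; lost on re-ionisation) | COc1ccc(/C=C/C2CCC(C(=O)/C=C/c3ccc(O)c(OC)c3)=C(/C=C/c3ccc(O)c(OC)c3)O2)cc1OC | intermediate (not isolated)
6 | (2E,2′E)-1,1′-[(2R)-2-(3,4-dimethoxyphenyl)cyclohex-3-ene-1,1-diyl]bis[3-(4-hydroxy-3-methoxyphenyl)prop-2-en-1-one] | COc1cc(/C=C/C(=O)C2(C(=O)/C=C/c3ccc(O)c(OC)c3)CCC=C[C@@H]2c2ccc(OC)c(OC)c2)ccc1O | target

## Step count and risk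

Total step count: 2
Longest linear sequence: 2 steps (1 → 2 → 6); curcumin 3 enters in the last step.

Steps most likely to fail: the route has only two steps, so both are ranked and there is no third to list.

First, step 2 (the proposed new step). The risks are:
- low ee from uncatalysed background cycloaddition, or from a concerted Claisen rearrangement of non-selectively formed 5;
- Michael addition of curcumin to 4 (methylene-bis-curcumin);
- acid-induced oligomerisation of 2;
- low solubility of 3 in CHCl3;
- slow erosion of ee if the benzylic/allylic C–C bond of 6 re-ionises (hence the cold, prompt quench).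

A more confined, more acidic imidodiphosphorimidate acid is the first variation to try. The fallback uses only known chemistry, sets out from 3 (with 2 and paraformaldehyde) and comes back at 6. The three components are combined without chiral acid under ethylenediammonium diacetate catalysis in MeCN at 60 °C (domino Knoevenagel/cycloaddition through 4). The crude product is then heated in toluene at 100 °C so that any 5 undergoes Claisen rearrangement. This gives the racemic cyclohexene (±)-(2E,2′E)-1,1′-[2-(3,4-dimethoxyphenyl)cyclohex-3-ene-1,1-diyl]bis[3-(4-hydroxy-3-methoxyphenyl)prop-2-en-1-one] F1. Preparative chiral SFC on an amylose tris(3,5-dimethylphenylcarbamate) phase then separates 6 from the (S)-enantiomer (2E,2′E)-1,1′-[(2S)-2-(3,4-dimethoxyphenyl)cyclohex-3-ene-1,1-diyl]bis[3-(4-hydroxy-3-methoxyphenyl)prop-2-en-1-one] F2, which is discarded.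

Second, step 1. The olefination itself is routine; the risk is loss of the electron-rich diene 2 by dimerisation or polymerisation during isolation from triphenylphosphine oxide and on storage. The fallback sets out from 1 and comes back at 2 by a Peterson olefination. Addition of TMSCH2MgCl to 1 (THF, −78 → 0 °C) gives the storable β-hydroxysilane (E)-4-(3,4-dimethoxyphenyl)-1-(trimethylsilyl)but-3-en-2-ol F3. Treatment with KH in THF (0 °C → rt, syn-elimination) immediately before step 2 releases 2 with only volatile or water-soluble by-products.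

## Further compounds

F1 | step 2 | (±)-(2E,2′E)-1,1′-[2-(3,4-dimethoxyphenyl)cyclohex-3-ene-1,1-diyl]bis[3-(4-hydroxy-3-methoxyphenyl)prop-2-en-1-one] (racemate) | COc1cc(/C=C/C(=O)C2(C(=O)/C=C/c3ccc(O)c(OC)c3)CCC=CC2c2ccc(OC)c(OC)c2)ccc1O
F2 | step 2 | (2E,2′E)-1,1′-[(2S)-2-(3,4-dimethoxyphenyl)cyclohex-3-ene-1,1-diyl]bis[3-(4-hydroxy-3-methoxyphenyl)prop-2-en-1-one] | COc1cc(/C=C/C(=O)C2(C(=O)/C=C/c3ccc(O)c(OC)c3)CCC=C[C@H]2c2ccc(OC)c(OC)c2)ccc1O
F3 | step 1 | (E)-4-(3,4-dimethoxyphenyl)-1-(trimethylsilyl)but-3-en-2-ol | COc1ccc(/C=C/C(O)C[Si](C)(C)C)cc1OC
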